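**Locants.** C1–C20 are labdane locants throughout (ring A = C1–C5, C10; ring B = C5–C10). "Axial" and "equatorial" refer to the chair–chair trans-decalin.

## The problem

Target 35 is an ent-labdane: a trans-fused decalin with five stereocentres (C1, C4, C5, C9, C10), two of them quaternary (C4, C10). It carries an exocyclic 8(17)-methylene and an (E)-12,14-diene chain on C9. The core stereochemical task is the contiguous array C1(OAc)–C10(CH3)–C9(chain), with the C1 oxygen equatorial and cis to the axial C20 methyl, together with the trans relation of H5 to C20. C4 lies away from all other functionality, but once the decalin exists its axial ester (cis to C20) can be set by enolate alkylation on the face opposite C20. C9 holds the only epimerisable hydrogen and is allylic to the 8(17)-alkene. Three groups limit the order of events: the diene (acid, heat, radicals), the 8(17)-alkene (it moves into conjugation whenever C11 is a carbonyl and base is present) and the acetate (hydride, amide bases). The enabling feature is the sequence O–C1 / quaternary C10 / C9 bearing a carbon (C11) that can be a carboxyl / C8 as a carbonyl equivalent. Read backwards, this is a C1 ketyl adding to C10 of a C9=C10 enoate, whose C9 enolate closes ring B on a C8 ketone. If that works, one stereocentre (C5) has to control the rest.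

## Retrosynthesis

**Diene (35 ⇒ 34 ⇒ 33).** C14=C15 and C12=C13 are cut by two Wittig reactions, through enal 34 back to the C12 aldehyde 33. A one-step allyl-ylide or sulfone olefination would be shorter but is not reliably E-selective for a trisubstituted alkene; the stabilised α-methyl ylide is. The forward steps must tolerate the acetate and leave C9 alone.

**C12, the acetate and C4 (33 ⇒ 32 ⇒ 31 ⇒ 29 ⇒ 28).** C11–C12 is cut by a methoxymethylene Wittig on lactol 28. This one step adds C12, keeps it masked as enol ether 29 and frees the C1 hydroxyl. With no other acidic site in 29, the C4–CH3 bond is cut next (enolate methylation, 29 → 31). Acetylation (32) must precede unmasking of the aldehyde (33), otherwise C1–OH and C12 would form a six-membered lactol. Putting the acetate on earlier is excluded because it would not survive the hydride and amide-base steps.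

**Lactone as a relay (28 ⇒ 27 ⇒ 25 ⇒ 24).** The C1 oxygen and the C11 carboxyl sit on the two equatorial positions flanking C10 and can be tied into a γ-lactone. The lactone protects C1–OH, makes C11 the most reactive carbonyl towards i-Bu2AlH (lactol 28), and dictates the C9 configuration when the conjugated lactone 25 is deconjugated to 27. One of the two C4 esters is removed beforehand on the robust conjugated lactone (24 → 25). Removing it first and re-alkylating later fixes C4 in two steps, against three for a selective reduction and deoxygenation of the equatorial ester.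

**Functional-group adjustment (24 ⇒ 21).** Acid turns the tert-butyl ester, the C1 hydroxyl and the tertiary C8 hydroxyl of diol 21 into the unsaturated lactone. C8 and C9 are erased here, so only C1, C5 and C10 of 21 need to be right.

**Key disconnection (21 ⇒ 19).** C1–C10 and C8–C9 are cut together. Acyclic keto aldehyde 19 has a single stereocentre (C5), a (Z)-enoate and a non-stereogenic malonate at C4. The forward reaction must reduce the aldehyde before the ketone, add the ketyl to a β,β-disubstituted enoate, and let the samarium enolate undergo the aldol before it is protonated. Cutting either bond alone would require a regioselective ester enolate in the presence of a methyl ketone, which is not available by deprotonation.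

**Enoate (19 ⇒ 18 ⇒ 16 ⇒ 13).** After acetal hydrolysis, C10–C20 is cut (syn-methylcupration of ynoate 16) and then C9–C11 (carboxylation of alkyne 13). Only syn addition of CH3 and H across an ynoate places C5 cis to the ester; olefination of a methyl ketone or carbometallation of the terminal alkyne would give the other isomer.

**C5 (13 ⇒ 12 ⇒ 10 ⇒ 8 ⇒ 6 + 7).** The alkyne comes from the vinyl group of 10 (ozonolysis to 12, one-carbon homologation). C3–C4 is cut by malonate alkylation with 9, and C4–C5 by iridium-catalysed allylic alkylation of carbonate 6 with malonate 7. A copper-catalysed propargylic substitution would reach 13 more directly, but alkyl-substituted propargylic esters are its least selective substrates. The iridium reaction is dependable for alkyl-substituted allyl carbonates, and the two extra steps are accepted for that.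

**Carbonate (6 ⇒ 5 ⇒ 4 ⇒ 2 + 3 ⇒ 1).** Cross-metathesis of the ketal of hex-5-en-2-one (1) with methyl acrylate (3), reduction and carbonate formation give 6 as the pure E isomer, which the iridium step needs.

## Roads not taken

**Alternative 1: conjugate vinylation and alkylation of a ring B enone.** The cuts are C1–C10 and C9–C11 on enone A2. Copper-mediated conjugate vinylation at C10, anti to the C5 arm, followed by alkylation at C9 with allylic bromide A3, would give ketone A1. Its merits are real: the whole C11–C14 chain with its (E)-trisubstituted alkene arrives in one operation, and the C8 ketone can be methylenated directly to the 8(17)-alkene. The chosen plan spends about eight steps on those two features and has to pass through a deconjugation. The weak points lie elsewhere. Conjugate addition to a β,β-disubstituted enone next to a C5 substituent is slow, and the hindered enolate alkylates reluctantly and may equilibrate towards C7. Ring A is left entirely unbuilt. The C1 oxygen (absent in A1), its cis relation to C20, the C2–C3 bond and both carbon substituents of quaternary C4 would each need a separate stereocontrolled operation. The chosen plan sets against the side-chain advantage that ring A, the C1 oxygen, C10 and the ring fusion are made in one step from one stereocentre.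

**Alternative 2: ester-enolate Claisen contraction to ring B.** The cut is C5–C10, made by an Ireland–Claisen rearrangement in which a six-membered lactone ring is exchanged for carbocyclic ring B through a boat transition state, giving acid A4. Chirality transfer in such rearrangements is dependable, the quaternary C10 is formed in a concerted step with predictable geometry, and C1 arrives already oxidised. For this target the product is a poor fit. C1 is at the acid level and must become a secondary alcohol with a new stereocentre after C1–C2 is formed. C4 is a bare methylene that still needs both of its carbon substituents. The ring B alkene sits at C6–C7, where the target has none, while C8 and C9 are unfunctionalised. In forming C10 this route is the safer one, since the chosen plan relies on radical addition to a hindered enoate. The chosen plan offsets that by delivering both rings, four stereocentres and usable functionality at C1, C8 and C9 in the same step.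

**Alternative 3: pyrone Diels–Alder to a bridged lactone.** The cuts are C4–C5 and C1–C10. Cycloaddition of 3-methyl-2-pyrone A6 across its C3 and C6 to enal A7 would give the endo adduct A5. This is the most convergent idea considered. It sets C1, C4, C5 and C10 at once, the lactone bridge delivers the C1 oxygen and the C4 carboxyl cis to each other exactly as in 35, and the vinyl bromide and formyl groups are placed for a ring B closure that would give the 8(17)-alkene directly. On C4 it is better than the chosen plan, which needs a decarboxylation and a methylation. Its weak points are in the key step itself. An unactivated 2-pyrone is a poor diene towards a β-alkyl α-methyl enal. The adduct loses carbon dioxide on heating, which limits how hard the reaction can be forced. Regio-, endo- and absolute control would all have to come from a catalyst in a reaction class where asymmetric catalysis is established mainly for hydroxy-substituted pyrones. C9 would then emerge as a carbinol that must still be turned into the chain-bearing centre. The chosen plan is longer but rests on a better-understood cascade and a reliable catalytic entry to its single controlling stereocentre.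

Key step: step 12

**Assumption (step 5).** The ligand antipode is the one that the established facial model for this iridium catalyst assigns to the 3S product 8; both antipodes are available.

**Remark.** 25, 27, 28 and 29 are carried as C4 epimer mixtures (28 also as anomers, 29 as E/Z enol ethers). These elements are written without descriptors and are all removed by step 20.

## Route

Step 1
Reactants: 1 hex-5-en-2-one
Product: 2 2-(but-3-en-1-yl)-2-methyl-1,3-dioxolane
Conditions: ethylene glycol, TsOH·H2O (cat.), toluene, reflux, Dean–Stark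
Reagents that add atoms: ethylene glycol, OCCO
Why: Acid-catalysed ketalisation with azeotropic removal of water; the dioxolane masks the future C8 ketone against the later amide-base, acetylide and cuprate steps.

Step 2
Reactants: 2 2-(but-3-en-1-yl)-2-methyl-1,3-dioxolane; 3 methyl acrylate
Product: 4 methyl (2E)-5-(2-methyl-1,3-dioxolan-2-yl)pent-2-enoate
Conditions: second-generation Grubbs catalyst (H2IMes)(PCy3)Cl2Ru=CHPh (2 mol%), CH2Cl2, 40 °C
Reagents that add atoms: none
Why: Olefin cross-metathesis of a terminal alkene with an acrylate is selective for the cross product and gives the E enoate, which step 5 needs as a single geometric isomer.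

Step 3
Reactants: 4 methyl (2E)-5-(2-methyl-1,3-dioxolan-2-yl)pent-2-enoate
Product: 5 (2E)-5-(2-methyl-1,3-dioxolan-2-yl)pent-2-en-1-ol
Conditions: i-Bu2AlH (2.2 equiv), CH2Cl2, −78 °C; aq. potassium sodium tartrate
Reagents that add atoms: none
Why: 1,2-Reduction of an enoate to the allylic alcohol with i-Bu2AlH; the ketal is inert.

Step 4
Reactants: 5 (2E)-5-(2-methyl-1,3-dioxolan-2-yl)pent-2-en-1-ol
Product: 6 methyl (2E)-5-(2-methyl-1,3-dioxolan-2-yl)pent-2-en-1-yl carbonate
Conditions: ClCO2Me, pyridine, CH2Cl2, 0 °C
Reagents that add atoms: methyl chloroformate, COC(=O)Cl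
Why: Acylation of a primary allylic alcohol with a chloroformate gives the methyl carbonate, the standard leaving group for iridium-catalysed allylic substitution.

Step 5
Reactants: 6 methyl (2E)-5-(2-methyl-1,3-dioxolan-2-yl)pent-2-en-1-yl carbonate; 7 dimethyl malonate
Product: 8 dimethyl 2-[(3S)-5-(2-methyl-1,3-dioxolan-2-yl)pent-1-en-3-yl]propanedioate
Conditions: [Ir(cod)Cl]2 (2 mol%), O,O'-(1,1'-binaphthalene-2,2'-diyl) N,N-bis(1-phenylethyl)phosphoramidite (4 mol%), TBD (cat.), THF, rt
Reagents that add atoms: none
Why: Iridium-catalysed asymmetric allylic alkylation of a linear (E)-allyl carbonate: the malonate attacks the substituted terminus of the cyclometallated iridium–phosphoramidite allyl complex, giving the branched product and setting C5 (3S) under catalyst control; methoxide released from the carbonate generates the nucleophile.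

Step 6
Reactants: 8 dimethyl 2-[(3S)-5-(2-methyl-1,3-dioxolan-2-yl)pent-1-en-3-yl]propanedioate; 9 2-(2-bromoethyl)-1,3-dioxolane
Product: 10 dimethyl 2-[2-(1,3-dioxolan-2-yl)ethyl]-2-[(3S)-5-(2-methyl-1,3-dioxolan-2-yl)pent-1-en-3-yl]propanedioate
Conditions: NaH, DMF, 0 °C; then 9, NaI (cat.), 60 °C
Reagents that add atoms: none
Why: Malonate alkylation (SN2) with a primary bromide under iodide catalysis; C4 becomes quaternary and non-stereogenic, and the C5 hydrogen is not acidic.

Step 7
Reactants: 10 dimethyl 2-[2-(1,3-dioxolan-2-yl)ethyl]-2-[(3S)-5-(2-methyl-1,3-dioxolan-2-yl)pent-1-en-3-yl]propanedioate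
Product: 12 dimethyl 2-[2-(1,3-dioxolan-2-yl)ethyl]-2-[(2R)-4-(2-methyl-1,3-dioxolan-2-yl)-1-oxobutan-2-yl]propanedioate, via ozonide 11 (not isolated)
Conditions: O3, CH2Cl2, −78 °C; then PPh3, −78 °C to rt
Reagents that add atoms: ozone, [O-][O+]=O
Why: Ozonolysis of the only alkene with reductive cleavage of the ozonide; acetals and esters do not react at −78 °C when ozone is stopped at the end point.

Step 8
Reactants: 12 dimethyl 2-[2-(1,3-dioxolan-2-yl)ethyl]-2-[(2R)-4-(2-methyl-1,3-dioxolan-2-yl)-1-oxobutan-2-yl]propanedioate
Product: 13 dimethyl 2-[2-(1,3-dioxolan-2-yl)ethyl]-2-[(3S)-5-(2-methyl-1,3-dioxolan-2-yl)pent-1-yn-3-yl]propanedioate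
Conditions: dimethyl (1-diazo-2-oxopropyl)phosphonate, K2CO3, MeOH, 0 °C to rt
Reagents that add atoms: dimethyl (1-diazo-2-oxopropyl)phosphonate, CC(=O)C(=[N+]=[N-])P(=O)(OC)OC
Why: Ohira–Bestmann (Seyferth–Gilbert) homologation of an aldehyde to a terminal alkyne under mild carbonate conditions; C5 is flanked by a quaternary carbon and the reaction is run cold and short to avoid epimerisation.

Step 9
Reactants: 13 dimethyl 2-[2-(1,3-dioxolan-2-yl)ethyl]-2-[(3S)-5-(2-methyl-1,3-dioxolan-2-yl)pent-1-yn-3-yl]propanedioate; 14 di-tert-butyl dicarbonate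
Product: 16 dimethyl 2-[(4S)-1-tert-butoxy-6-(2-methyl-1,3-dioxolan-2-yl)-1-oxohex-2-yn-4-yl]-2-[2-(1,3-dioxolan-2-yl)ethyl]propanedioate, via lithium acetylide 15 (not isolated)
Conditions: LiN(i-Pr)2 (1.1 equiv), THF, −78 °C; then 14, −78 to 0 °C; aq. NH4Cl
Reagents that add atoms: none
Why: Deprotonation of the terminal alkyne (the only acidic C–H, since the malonate is fully substituted) and acylation of the acetylide with the dicarbonate gives the tert-butyl ynoate.

Step 10
Reactants: 16 dimethyl 2-[(4S)-1-tert-butoxy-6-(2-methyl-1,3-dioxolan-2-yl)-1-oxohex-2-yn-4-yl]-2-[2-(1,3-dioxolan-2-yl)ethyl]propanedioate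
Product: 18 dimethyl 2-[(2Z,4S)-1-tert-butoxy-3-methyl-6-(2-methyl-1,3-dioxolan-2-yl)-1-oxohex-2-en-4-yl]-2-[2-(1,3-dioxolan-2-yl)ethyl]propanedioate, via alkenylcuprate 17 (not isolated)
Conditions: Me2CuLi (from CuI and 2 MeLi), THF, −78 °C; MeOH at −78 °C, then aq. NH4Cl
Reagents that add atoms: lithium dimethylcuprate, [Li+].C[Cu-]C
Why: Syn-carbocupration of an ynoate and protonation of the alkenylcuprate with retention place the new methyl (C20) trans to the ester and C5 cis to it, giving the (Z)-enoate; low temperature prevents equilibration through the allenolate.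

Step 11
Reactants: 18 dimethyl 2-[(2Z,4S)-1-tert-butoxy-3-methyl-6-(2-methyl-1,3-dioxolan-2-yl)-1-oxohex-2-en-4-yl]-2-[2-(1,3-dioxolan-2-yl)ethyl]propanedioate
Product: 19 dimethyl 2-[(2Z,4S)-1-tert-butoxy-3-methyl-1,7-dioxooct-2-en-4-yl]-2-(3-oxopropyl)propanedioate
Conditions: 2 M HCl, THF, rt
Reagents that add atoms: water, O
Why: Acid-catalysed acetal hydrolysis of both dioxolanes; the tert-butyl ester and the trisubstituted (Z)-enoate are stable to dilute aqueous acid at room temperature.

Step 12
Reactants: 19 dimethyl 2-[(2Z,4S)-1-tert-butoxy-3-methyl-1,7-dioxooct-2-en-4-yl]-2-(3-oxopropyl)propanedioate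
Product: 21 1-tert-butyl 5,5-dimethyl (1S,2R,4aS,8S,8aR)-2,8-dihydroxy-2,8a-dimethyldecahydronaphthalene-1,5,5-tricarboxylate (labdane locants 1S,5S,8R,9S,10R), via monocyclic samarium enolate 20 (not isolated)
Conditions: SmI2 (2.5 equiv, 0.1 M), THF, −78 to −20 °C, slow addition of 19, no HMPA, no proton source; then aq. NH4Cl
Reagents that add atoms: none
Why: SmI2 transfers an electron to the aldehyde, the only carbonyl reduced at a useful rate in THF without HMPA, and the C1 ketyl adds to C10 of the (Z)-enoate; the α-ester radical at C9 is reduced to the trivalent samarium enolate 20, which adds to the C8 ketone. The closest known reaction type is the SmI2 ketyl–olefin cyclisation/intramolecular aldol cascade of aldehyde enoates that carry a second carbonyl group. Ring A closes 6-exo-trig (C1–C10), helped by the geminal diester at C4; ring B closes 6-(enolexo)-exo-trig (C8–C9). C10: allylic 1,3-strain with the cis ester holds C5–H in the alkene plane, the tether through C4 then reaches only one face, and C20 ends anti to H5 (trans fusion). C1: in the chair transition state the samarium-bound oxygen is pseudo-equatorial and turned away from the ester terminus, so the hydroxyl ends equatorial and cis to C20. C9 and C8: the chelated chair aldol should place the ester equatorial and the C8 oxygen axial, but both centres are erased in step 13 and need not be controlled. The step needs aldehyde-before-ketone chemoselectivity and aldol faster than protonation; leaving out HMPA and any proton source serves both, and the tert-butyl ester keeps the C1 alkoxide from lactonising onto C11 before the aldol.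

Step 13
Reactants: 21 1-tert-butyl 5,5-dimethyl (1S,2R,4aS,8S,8aR)-2,8-dihydroxy-2,8a-dimethyldecahydronaphthalene-1,5,5-tricarboxylate
Product: 24 dimethyl (1S,5S,10R)-8,10-dimethyl-decal-8-ene-4,4-dicarboxylate 9-carboxylic acid 1,11-lactone (conjugated γ-lactone; C11 carbonyl bonded to the 1-oxygen), via hydroxy acid 22 (not isolated), via hydroxy lactone 23 (not isolated)
Conditions: TFA, CH2Cl2, 0 °C to rt; evaporate; then TsOH·H2O (cat.), toluene, 90 °C
Reagents that add atoms: none
Why: Acidolysis of the tert-butyl ester gives acid 22, which lactonises onto the equatorial C1 hydroxyl (a trans-fused γ-lactone across the two positions flanking C10); acid-catalysed β-elimination of the tertiary C8 hydroxyl through the lactone enol then gives the conjugated tetrasubstituted alkene, the thermodynamic isomer.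

Step 14
Reactants: 24 conjugated lactone diester
Product: 25 methyl (1S,5R,10R)-8,10-dimethyl-decal-8-ene-4-carboxylate 9-carboxylic acid 1,11-lactone (C4 epimer mixture)
Conditions: LiCl, H2O (2 equiv), DMSO, 150 °C
Reagents that add atoms: none
Why: Krapcho dealkoxycarbonylation of a geminal dimethyl diester (chloride attack at O-methyl, loss of CO2, protonation); the conjugated lactone has nothing sensitive to hot neutral halide, and it does not matter which ester leaves.

Step 15
Reactants: 25 conjugated lactone monoester
Product: 27 methyl (1S,5R,9R,10R)-10-methyl-8-methylidene-decalin-4-carboxylate 9-carboxylic acid 1,11-lactone (C4 epimer mixture), via dilithium bis-enolate 26 (not isolated)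
Conditions: LiN(i-Pr)2 (2.5 equiv), THF, −78 °C; then AcOH in THF, −78 °C
Reagents that add atoms: none
Why: Deconjugative protonation: kinetic γ-deprotonation occurs at C17, the γ-carbon held syn to the lactone carbonyl, giving the exocyclic dienolate (the C4 ester is enolised too and simply reprotonated), and kinetic α-protonation at C9 gives the 8(17)-ene; C9 can only form with C11 cis to the C1 oxygen because both are held in the five-membered lactone, which is the target configuration.

Step 16
Reactants: 27 deconjugated lactone monoester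
Product: 28 methyl (1S,5R,9R,10R)-1,11-epoxy-11-hydroxy-10-methyl-8-methylidene-decalin-4-carboxylate bearing C11 on C9 (lactol; anomer and C4 epimer mixture)
Conditions: i-Bu2AlH (1.1 equiv), CH2Cl2, −78 °C; aq. potassium sodium tartrate
Reagents that add atoms: none
Why: Partial reduction of a γ-lactone to the lactol with one equivalent of i-Bu2AlH at −78 °C; the hindered ring ester at C4 reacts more slowly than the lactone.

Step 17
Reactants: 28 lactol
Product: 29 methyl (1S,5R,9R,10R)-1-hydroxy-9-(2-methoxyethenyl)-10-methyl-8-methylidene-decalin-4-carboxylate (E/Z and C4 epimer mixture)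
Conditions: Ph3P(CH2OMe)Cl, KN(SiMe3)2, THF, 0 °C; then 28, 0 °C to rt
Reagents that add atoms: (methoxymethyl)triphenylphosphonium chloride, COC[P+](c1ccccc1)(c1ccccc1)c1ccccc1.[Cl-]
Why: Wittig olefination of the lactol through its open hydroxy-aldehyde form (one-carbon homologation): C11–C12 is formed, C12 stays masked as an enol ether and the C1 hydroxyl is released.

Step 18
Reactants: 29 hydroxy enol ether
Product: 31 methyl (1S,4R,5S,9R,10R)-1-hydroxy-9-(2-methoxyethenyl)-4,10-dimethyl-8-methylidene-decalin-4-carboxylate, via dilithium alkoxide enolate 30 (not isolated)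
Conditions: LiN(i-Pr)2 (2.5 equiv), THF, −78 to −40 °C; then MeI (1.2 equiv), −78 to −20 °C; aq. NH4Cl
Reagents that add atoms: iodomethane, CI
Why: Ester enolate alkylation: the exocyclic C4 enolate is methylated on the equatorial face, away from the axial C20 methyl that blocks the other face, giving equatorial CH3 and axial ester (4R); the hindered lithium alkoxide at C1 is not methylated at low temperature.

Step 19
Reactants: 31 C4-methylated hydroxy enol ether
Product: 32 methyl (1S,4R,5S,9R,10R)-1-acetoxy-9-(2-methoxyethenyl)-4,10-dimethyl-8-methylidene-decalin-4-carboxylate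
Conditions: Ac2O, pyridine, DMAP (cat.), CH2Cl2, rt
Reagents that add atoms: acetic anhydride, CC(=O)OC(C)=O
Why: DMAP-catalysed acetylation of the equatorial secondary C1 alcohol; the enol ether and the alkene are inert to the basic acylation medium.

Step 20
Reactants: 32 acetoxy enol ether
Product: 33 methyl (1S,4R,5S,9R,10S)-1-acetoxy-4,10-dimethyl-8-methylidene-9-(2-oxoethyl)decalin-4-carboxylate
Conditions: 1 M HCl, THF, 0 °C to rt
Reagents that add atoms: water, O
Why: Mild acid hydrolysis of the enol ether to the aldehyde; the acetate now prevents hemiacetal formation between the C1 oxygen and C12, and the disubstituted exocyclic alkene does not migrate in dilute acid at room temperature.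

Step 21
Reactants: 33 C12 aldehyde
Product: 34 methyl (1S,4R,5S,9R,10S)-1-acetoxy-4,10-dimethyl-8-methylidene-9-[(2E)-3-methyl-4-oxobut-2-en-1-yl]decalin-4-carboxylate
Conditions: Ph3P=C(CH3)CHO, toluene, 90 °C
Reagents that add atoms: 2-(triphenylphosphoranylidene)propanal, CC(C=O)=P(c1ccccc1)(c1ccccc1)c1ccccc1
Why: Wittig reaction of an aldehyde with a stabilised α-methyl ylide gives the (E)-2-methyl enal (C12=C13) with the usual high E selectivity; the neutral conditions leave the acetate and C9 untouched.

Step 22
Reactants: 34 enal
Product: 35 methyl (1S,4R,5S,9R,10S)-1-acetoxylabda-8(17),12E,14-trien-19-oate (ent-labdane series; CNP0235031.1)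
Conditions: Ph3PCH3Br, KN(SiMe3)2, THF, −78 to 0 °C
Reagents that add atoms: methyltriphenylphosphonium bromide, C[P+](c1ccccc1)(c1ccccc1)c1ccccc1.[Br-]
Why: Wittig methylenation of the enal gives the terminal diene; at low temperature the aldehyde reacts far faster than the acetate or the hindered ester, and the C12 alkene geometry is not touched.

## Compound list

1 | hex-5-en-2-one | CC(=O)CCC=C | starting material
2 | 2-(but-3-en-1-yl)-2-methyl-1,3-dioxolane | CC1(CCC=C)OCCO1 | intermediate
3 | methyl acrylate | C=CC(=O)OC | starting material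
4 | methyl (2E)-5-(2-methyl-1,3-dioxolan-2-yl)pent-2-enoate | COC(=O)/C=C/CCC1(C)OCCO1 | intermediate
5 | (2E)-5-(2-methyl-1,3-dioxolan-2-yl)pent-2-en-1-ol | OC/C=C/CCC1(C)OCCO1 | intermediate
6 | methyl (2E)-5-(2-methyl-1,3-dioxolan-2-yl)pent-2-en-1-yl carbonate | COC(=O)OC/C=C/CCC1(C)OCCO1 | intermediate
7 | dimethyl malonate | COC(=O)CC(=O)OC | starting material
8 | dimethyl 2-[(3S)-5-(2-methyl-1,3-dioxolan-2-yl)pent-1-en-3-yl]propanedioate | COC(=O)C(C(=O)OC)[C@@H](CCC1(C)OCCO1)C=C | intermediate
9 | 2-(2-bromoethyl)-1,3-dioxolane | BrCCC1OCCO1 | starting material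
10 | dimethyl 2-[2-(1,3-dioxolan-2-yl)ethyl]-2-[(3S)-5-(2-methyl-1,3-dioxolan-2-yl)pent-1-en-3-yl]propanedioate | O1CCOC1CCC(C(=O)OC)(C(=O)OC)[C@@H](CCC2(C)OCCO2)C=C | intermediate
11 | ozonide of 10 (3-substituted 1,2,4-trioxolane; not isolated) | O1CCOC1CCC(C(=O)OC)(C(=O)OC)[C@@H](CCC2(C)OCCO2)C3OCOO3 | intermediate
12 | dimethyl 2-[2-(1,3-dioxolan-2-yl)ethyl]-2-[(2R)-4-(2-methyl-1,3-dioxolan-2-yl)-1-oxobutan-2-yl]propanedioate | O1CCOC1CCC(C(=O)OC)(C(=O)OC)[C@@H](CCC2(C)OCCO2)C=O | intermediate
13 | dimethyl 2-[2-(1,3-dioxolan-2-yl)ethyl]-2-[(3S)-5-(2-methyl-1,3-dioxolan-2-yl)pent-1-yn-3-yl]propanedioate | O1CCOC1CCC(C(=O)OC)(C(=O)OC)[C@@H](CCC2(C)OCCO2)C#C | intermediate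
14 | di-tert-butyl dicarbonate | CC(C)(C)OC(=O)OC(=O)OC(C)(C)C | starting material
15 | lithium acetylide of 13 (not isolated) | O1CCOC1CCC(C(=O)OC)(C(=O)OC)[C@@H](CCC2(C)OCCO2)C#C[Li] | intermediate
16 | dimethyl 2-[(4S)-1-tert-butoxy-6-(2-methyl-1,3-dioxolan-2-yl)-1-oxohex-2-yn-4-yl]-2-[2-(1,3-dioxolan-2-yl)ethyl]propanedioate | O1CCOC1CCC(C(=O)OC)(C(=O)OC)[C@@H](CCC2(C)OCCO2)C#CC(=O)OC(C)(C)C | intermediate
17 | lithium methyl(alkenyl)cuprate from syn addition to 16 (Cu on C9, cis to the new methyl; not isolated) | O1CCOC1CCC(C(=O)OC)(C(=O)OC)[C@@H](CCC2(C)OCCO2)/C(C)=C(\C(=O)OC(C)(C)C)[Cu-]C.[Li+] | intermediate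
18 | dimethyl 2-[(2Z,4S)-1-tert-butoxy-3-methyl-6-(2-methyl-1,3-dioxolan-2-yl)-1-oxohex-2-en-4-yl]-2-[2-(1,3-dioxolan-2-yl)ethyl]propanedioate | O1CCOC1CCC(C(=O)OC)(C(=O)OC)[C@@H](CCC2(C)OCCO2)/C(C)=C\C(=O)OC(C)(C)C | intermediate
19 | dimethyl 2-[(2Z,4S)-1-tert-butoxy-3-methyl-1,7-dioxooct-2-en-4-yl]-2-(3-oxopropyl)propanedioate | O=CCCC(C(=O)OC)(C(=O)OC)[C@@H](CCC(C)=O)/C(C)=C\C(=O)OC(C)(C)C | intermediate
20 | ring A trivalent samarium alkoxide/ester enolate (1S,5S,10R; not isolated) | CC(=O)CC[C@H]1[C@](C)(C=C(O[Sm](I)I)OC(C)(C)C)[C@@H](O[Sm](I)I)CCC1(C(=O)OC)C(=O)OC | intermediate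
21 | 1-tert-butyl 5,5-dimethyl (1S,2R,4aS,8S,8aR)-2,8-dihydroxy-2,8a-dimethyldecahydronaphthalene-1,5,5-tricarboxylate | CC(C)(C)OC(=O)[C@@H]1[C@](C)(O)CC[C@H]2[C@@]1(C)[C@@H](O)CCC2(C(=O)OC)C(=O)OC | intermediate
22 | (1S,2R,4aS,8S,8aR)-2,8-dihydroxy-5,5-bis(methoxycarbonyl)-2,8a-dimethyldecahydronaphthalene-1-carboxylic acid (not isolated) | OC(=O)[C@@H]1[C@](C)(O)CC[C@H]2[C@@]1(C)[C@@H](O)CCC2(C(=O)OC)C(=O)OC | intermediate
23 | 8-hydroxy 1,11-lactone diester (1S,5S,8R,9S,10R; not isolated) | O=C3[C@@H]1[C@](C)(O)CC[C@H]2[C@@]1(C)[C@@H](O3)CCC2(C(=O)OC)C(=O)OC | intermediate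
24 | conjugated (C8=C9) 1,11-lactone 4,4-diester (1S,5S,10R) | O=C3C1=C(C)CC[C@H]2[C@@]1(C)[C@@H](O3)CCC2(C(=O)OC)C(=O)OC | intermediate
25 | conjugated 1,11-lactone 4-monoester (1S,5R,10R; C4 epimer mixture) | O=C3C1=C(C)CC[C@H]2[C@@]1(C)[C@@H](O3)CCC2C(=O)OC | intermediate
26 | dilithium lactone dienolate/C4 ester enolate (not isolated) | [Li]OC3=C1C(=C)CC[C@H]2[C@@]1(C)[C@@H](O3)CCC2=C(OC)O[Li] | intermediate
27 | 8(17)-ene 1,11-lactone 4-monoester (1S,5R,9R,10R; C4 epimer mixture) | O=C3[C@@H]1C(=C)CC[C@H]2[C@@]1(C)[C@@H](O3)CCC2C(=O)OC | intermediate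
28 | 8(17)-ene 1,11-lactol 4-monoester (1S,5R,9R,10R; anomer and C4 epimer mixture) | OC3[C@@H]1C(=C)CC[C@H]2[C@@]1(C)[C@@H](O3)CCC2C(=O)OC | intermediate
29 | methyl (1S,5R,9R,10R)-1-hydroxy-9-(2-methoxyethenyl)-10-methyl-8-methylidene-decalin-4-carboxylate (E/Z and C4 epimer mixture) | COC=C[C@@H]1C(=C)CC[C@H]2[C@@]1(C)[C@@H](O)CCC2C(=O)OC | intermediate
30 | dilithium C1 alkoxide/C4 ester enolate of 29 (not isolated) | COC=C[C@@H]1C(=C)CC[C@H]2[C@@]1(C)[C@@H](O[Li])CCC2=C(OC)O[Li] | intermediate
31 | methyl (1S,4R,5S,9R,10R)-1-hydroxy-9-(2-methoxyethenyl)-4,10-dimethyl-8-methylidene-decalin-4-carboxylate | COC=C[C@@H]1C(=C)CC[C@H]2[C@@]1(C)[C@@H](O)CC[C@@]2(C)C(=O)OC | intermediate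
32 | methyl (1S,4R,5S,9R,10R)-1-acetoxy-9-(2-methoxyethenyl)-4,10-dimethyl-8-methylidene-decalin-4-carboxylate | COC=C[C@@H]1C(=C)CC[C@H]2[C@@]1(C)[C@@H](OC(C)=O)CC[C@@]2(C)C(=O)OC | intermediate
33 | methyl (1S,4R,5S,9R,10S)-1-acetoxy-4,10-dimethyl-8-methylidene-9-(2-oxoethyl)decalin-4-carboxylate | O=CC[C@@H]1C(=C)CC[C@H]2[C@@]1(C)[C@@H](OC(C)=O)CC[C@@]2(C)C(=O)OC | intermediate
34 | methyl (1S,4R,5S,9R,10S)-1-acetoxy-4,10-dimethyl-8-methylidene-9-[(2E)-3-methyl-4-oxobut-2-en-1-yl]decalin-4-carboxylate | O=C/C(C)=C/C[C@@H]1C(=C)CC[C@H]2[C@@]1(C)[C@@H](OC(C)=O)CC[C@@]2(C)C(=O)OC | intermediate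
35 | methyl (1S,4R,5S,9R,10S)-1-acetoxylabda-8(17),12E,14-trien-19-oate (CNP0235031.1) | C=C/C(C)=C/C[C@@H]1C(=C)CC[C@H]2[C@@]1(C)[C@@H](OC(C)=O)CC[C@@]2(C)C(=O)OC | target

## Step count and risks

Total: 22 steps. Longest linear sequence: 22 steps (1 → 35); all other inputs are commercial.

**Step 12 (key step).** The most likely failure is that the samarium enolate 20 is protonated, or the aldolate reverts, before the C8–C9 bond to the hindered methyl ketone is secured, so that only ring A is formed. Competing electron transfer to the ketone, followed by closure of that ketyl onto C10, is the second concern. Fallback: starting from 19, the reduction would be run in the presence of Me3SiCl so that the enolate and the alkoxide are intercepted as the bis(trimethylsilyl) ketene acetal F1. Ring B would then be closed in a separate Lewis-acid step (TiCl4, CH2Cl2, −78 °C, intramolecular Mukaiyama aldol onto the C8 ketone). Aqueous acid work-up removes the silyl groups and returns to 21.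

**Step 15.** Regiocontrol of the γ-deprotonation may be lost (C7 instead of C17), or the alkene may return into conjugation during quench or work-up. Fallback: starting from 25, photochemical deconjugation (254 nm, hexane, a trace of weak amine base) would give 27 directly. The photodienol forms by a 1,5-hydrogen shift that only the γ-carbon syn to the carbonyl (C17) can undergo, and the lactone again fixes C9. This fallback makes no new compound (F0).

**Step 17.** The open hydroxy aldehyde is β,γ-unsaturated and hindered. Under the basic ylide the exocyclic alkene may migrate into conjugation with the aldehyde, or C9 may epimerise, before olefination occurs. Fallback: starting from 28, non-basic Takai–Lombardo methylenation (Zn, CH2Br2, TiCl4) would give the vinyl carbinol F2. The enolate methylation of step 18 gives F3 and acetylation gives the vinyl acetate F4. An aldehyde-selective Wacker oxidation of the monosubstituted vinyl group (PdCl2(PhCN)2, CuCl2, AgNO2, t-BuOH/MeNO2, O2; the 1,1-disubstituted alkene is inert) then returns to 33.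

**Step 10.** Alkene geometry may erode by isomerisation of the alkenylcuprate through its allenolate, or addition at the hindered β-carbon may stall. Fallback: starting from 12, Roskamp homologation (tert-butyl diazoacetate, SnCl2) would give the β-keto ester F5. Triflation under non-chelating conditions (Tf2O, aqueous Me4NOH) gives the (E)-enol triflate F6. Stereoretentive methyl coupling (MeMgBr, Fe(acac)3 cat., THF, −30 °C) returns to 18, bypassing steps 8–10.

**Step 8.** The α-branched aldehyde may epimerise at C5 in carbonate/methanol before it is homologated. Fallback: starting from 12, Corey–Fuchs olefination under non-basic conditions (CBr4, PPh3, Zn) would give the dibromoalkene F7. Treatment with n-BuLi (2 equiv, THF, −78 °C; halogen–lithium exchange and rearrangement outpace addition to the neopentyl-type esters) and trapping of the acetylide with 14 returns to 16.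

## Further compounds

F1 | step 12 | ring A bis(trimethylsilyl) compound: tert-butyl trimethylsilyl ketene acetal at C9/C11 and 1-O-trimethylsilyl ether (1S,5S,10R) | CC(=O)CC[C@H]1[C@](C)(C=C(O[Si](C)(C)C)OC(C)(C)C)[C@@H](O[Si](C)(C)C)CCC1(C(=O)OC)C(=O)OC
F0 | step 15 | none | none
F2 | step 17 | methyl (1S,5R,9R,10R)-9-ethenyl-1-hydroxy-10-methyl-8-methylidene-decalin-4-carboxylate (C4 epimer mixture) | C=C[C@@H]1C(=C)CC[C@H]2[C@@]1(C)[C@@H](O)CCC2C(=O)OC
F3 | step 17 | methyl (1S,4R,5S,9R,10R)-9-ethenyl-1-hydroxy-4,10-dimethyl-8-methylidene-decalin-4-carboxylate | C=C[C@@H]1C(=C)CC[C@H]2[C@@]1(C)[C@@H](O)CC[C@@]2(C)C(=O)OC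
F4 | step 17 | methyl (1S,4R,5S,9R,10R)-1-acetoxy-9-ethenyl-4,10-dimethyl-8-methylidene-decalin-4-carboxylate | C=C[C@@H]1C(=C)CC[C@H]2[C@@]1(C)[C@@H](OC(C)=O)CC[C@@]2(C)C(=O)OC
F5 | step 10 | dimethyl 2-[(4R)-1-tert-butoxy-6-(2-methyl-1,3-dioxolan-2-yl)-1,3-dioxohexan-4-yl]-2-[2-(1,3-dioxolan-2-yl)ethyl]propanedioate | O1CCOC1CCC(C(=O)OC)(C(=O)OC)[C@@H](CCC2(C)OCCO2)C(=O)CC(=O)OC(C)(C)C
F6 | step 10 | dimethyl 2-[(2E,4R)-1-tert-butoxy-6-(2-methyl-1,3-dioxolan-2-yl)-1-oxo-3-(trifluoromethylsulfonyloxy)hex-2-en-4-yl]-2-[2-(1,3-dioxolan-2-yl)ethyl]propanedioate | O1CCOC1CCC(C(=O)OC)(C(=O)OC)[C@@H](CCC2(C)OCCO2)/C(OS(=O)(=O)C(F)(F)F)=C\C(=O)OC(C)(C)C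
F7 | step 8 | dimethyl 2-[(3S)-1,1-dibromo-5-(2-methyl-1,3-dioxolan-2-yl)pent-1-en-3-yl]-2-[2-(1,3-dioxolan-2-yl)ethyl]propanedioate | O1CCOC1CCC(C(=O)OC)(C(=O)OC)[C@@H](CCC2(C)OCCO2)C=C(Br)Br
A1 | alternative 1 | methyl 2-{3-[(2E)-4-(4-methoxybenzyloxy)-3-methylbut-2-en-1-yl]-2-methyl-4-oxo-2-vinylcyclohexyl}acetate | COc1ccc(COC/C(C)=C/C[C@@H]2C(=O)CC[C@H](CC(=O)OC)[C@@]2(C)C=C)cc1
A2 | alternative 1 | methyl 2-[(1R)-2-methyl-4-oxocyclohex-2-en-1-yl]acetate | COC(=O)C[C@H]1CCC(=O)C=C1C
A3 | alternative 1 | 1-{[(2E)-4-bromo-2-methylbut-2-en-1-yl]oxymethyl}-4-methoxybenzene | COc1ccc(COC/C(C)=C/CBr)cc1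
A4 | alternative 2 | 2-[2-(tert-butyldimethylsilyloxy)ethyl]-1-methylcyclohex-3-ene-1-carboxylic acid | OC(=O)[C@@]1(C)CCC=C[C@@H]1CCO[Si](C)(C)C(C)(C)C
A5 | alternative 3 | 8-(3-bromobut-3-en-1-yl)-4,7-dimethyl-3-oxo-2-oxabicyclo[2.2.2]oct-5-ene-7-carbaldehyde (endo adduct) | C=C(Br)CC[C@H]1[C@](C)(C=O)[C@H]2OC(=O)[C@]1(C)C=C2
A6 | alternative 3 | 3-methyl-2H-pyran-2-one | CC1=CC=COC1=O
A7 | alternative 3 | (2E)-6-bromo-2-methylhepta-2,6-dienal | C=C(Br)CC/C=C(\C)C=O
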